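The target is a meso oxolane: the two syringyl groups on C2/C5 are cis, the two CH2OH groups on C3/C4 are cis, and each aryl is trans to its neighbour. The ring is disconnected into syringaldehyde (ring O and C5) and a three-carbon donor–acceptor cyclopropane (C2, C3, C4) in which the two future CH2OH groups are tied up as a cis-fused γ-lactone. A Lewis-acid-catalysed (3+2) cycloaddition joins the aldehyde oxygen to the benzylic cyclopropane carbon and the aldehyde carbon to the acceptor carbon, setting all ring stereocentres relative to the lactone. Because the target is achiral, racemic intermediates suffice; decarboxylation and hydride reduction finish the synthesis.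

Key step: step 8

Remark: intermediates 9 and 12–15 are chiral and are made as racemates; their SMILES show one enantiomer with the intended relative configuration. Both enantiomers converge on the same meso target.

Step 1
Reactants: 1 4-bromo-2,6-dimethoxyphenol
Product: 2 4-bromo-2,6-dimethoxyphenyl pivalate
Conditions: PivCl (1.3 equiv), Et3N, DMAP (cat.), CH2Cl2, 0 °C → rt
Reagents that add atoms: pivaloyl chloride, CC(C)(C)C(Cl)=O
Why: DMAP-catalysed O-acylation of the phenol; the pivalate survives every later step, keeps the aryl ring a moderate donor and is designed to fall off in the final hydride reduction.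

Step 2
Reactants: 2 4-bromo-2,6-dimethoxyphenyl pivalate; 3 propargyl alcohol
Product: 4 4-(3-hydroxyprop-1-yn-1-yl)-2,6-dimethoxyphenyl pivalate
Conditions: PdCl2(PPh3)2 (3 mol%), CuI (5 mol%), Et3N, DMF, 70 °C
Reagents that add atoms: none
Why: Sonogashira coupling at the unhindered C–Br bond; the free propargylic OH and the aryl pivalate are tolerated under amine base.

Step 3
Reactants: 4 4-(3-hydroxyprop-1-yn-1-yl)-2,6-dimethoxyphenyl pivalate
Product: 5 4-[(Z)-3-hydroxyprop-1-en-1-yl]-2,6-dimethoxyphenyl pivalate
Conditions: H2 (1 atm), Pd/CaCO3 poisoned with Pb(OAc)2, quinoline, EtOAc, rt, stopped after 1 equiv H2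
Reagents that add atoms: none
Why: Semi-hydrogenation over poisoned Pd/CaCO3 (Lindlar reduction) delivers both hydrogens to one face of the alkyne, so the Z alkene should form.

Step 4
Reactants: 5 4-[(Z)-3-hydroxyprop-1-en-1-yl]-2,6-dimethoxyphenyl pivalate; 6 methyl malonyl chloride
Product: 7 (Z)-cinnamyl methyl malonate
Conditions: pyridine, CH2Cl2, 0 °C
Reagents that add atoms: none
Why: Acylation of the primary allylic alcohol by the acid chloride; the Z alkene is not touched under these mild basic conditions.

Step 5
Reactants: 7 (Z)-cinnamyl methyl malonate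
Product: 8 (Z)-cinnamyl methyl 2-diazomalonate
Conditions: p-ABSA (1.2 equiv), Et3N, MeCN, 0 °C → rt
Reagents that add atoms: 4-acetamidobenzenesulfonyl azide (p-ABSA), CC(=O)Nc1ccc(cc1)S(=O)(=O)N=[N+]=[N-]
Why: Regitz diazo transfer to the doubly activated methylene of the malonate.

Step 6
Reactants: 8 (Z)-cinnamyl methyl 2-diazomalonate
Product: 9 6-endo-aryl cyclopropane-fused lactone ester (racemic)
Conditions: Rh2(OAc)4 (2 mol%), ClCH2CH2Cl, 60 °C, slow addition of 8
Reagents that add atoms: none
Why: Intramolecular cyclopropanation by concerted syn addition of the rhodium carbene to the Z alkene, which places the aryl group endo (cis to the lactone CH2), while the five-membered tether forces the cis ring fusion, so all three stereocentres are fixed relative to one another.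

Step 7
Reactants: 10 syringaldehyde
Product: 11 4-formyl-2,6-dimethoxyphenyl pivalate
Conditions: PivCl (1.3 equiv), Et3N, DMAP (cat.), CH2Cl2, 0 °C → rt
Reagents that add atoms: pivaloyl chloride, CC(C)(C)C(Cl)=O
Why: DMAP-catalysed O-acylation of the phenol, giving the aldehyde partner with the same protecting group as 9.

Step 8
Reactants: 9 6-endo-aryl cyclopropane-fused lactone ester (racemic); 11 4-formyl-2,6-dimethoxyphenyl pivalate
Product: 13 cis-fused 4,6-diaryl furofuranone 6a-methyl ester (racemic), via oxocarbenium enolate zwitterion 12 (not isolated)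
Conditions: 11 (3 equiv), Sn(OTf)2 (10 mol%), ClCH2CH2Cl, rt → 45 °C
Reagents that add atoms: none
Why: Sn(OTf)2 chelates the lactone and ester carbonyls on C1 of 9 and polarises the C1–C6 bond, the carbonyl oxygen of 11 attacks the benzylic carbon C6 anti to the departing C1 (SN2-like, inversion) to give the tin-bound zwitterion 12, and its enolate carbon then adds to the oxocarbenium carbon in an intramolecular aldol-type step. The closest known reaction type is the Lewis-acid-catalysed (3+2) cycloaddition of 2-arylcyclopropane-1,1-dicarboxylates with aldehydes, which gives 2,5-cis-oxolanes with inversion at the donor carbon. The oxolane ring closes in a 5-(enolexo)-endo-trig mode onto a cationic C=O+ unit, the case in which 5-endo closure is facile. The aryl-bearing carbon that was C6 is controlled by inversion of the endo-aryl cyclopropane (the aryl ends up trans to the lactone CH2), the aryl-bearing carbon from 11 by closure through the E oxocarbenium ion with its aryl group pseudo-equatorial on the convex face (cis to the first aryl), and the quaternary ring-fusion carbon by the lactone, which can only be cis-fused. The step needs cleavage of C1–C6 and not C1–C5, secured because only C6 is benzylic and flanked by both acceptors, and it needs convex-face selectivity for both aryl groups, which retro-aldol equilibration under the Lewis acid should reinforce. The moderate donor strength of the pivaloyloxy-substituted ring should keep the opening stereospecific, and an ionised pathway would still be expected to close to the same convex-face isomer.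

Step 9
Reactants: 13 cis-fused 4,6-diaryl furofuranone 6a-methyl ester (racemic)
Product: 15 cis-fused 4,6-diaryl furofuranone (racemic), via lithium carboxylate 14 (not isolated)
Conditions: LiCl (3 equiv), H2O (2 equiv), DMSO, 130 °C
Reagents that add atoms: none
Why: Krapcho dealkoxycarbonylation, in which chloride demethylates the angular ester to give 14, CO2 is lost, and the lactone enolate can only be protonated to the cis-fused bicycle, leaving the lactone carbonyl cis to the lactone CH2 and trans to the neighbouring aryl group.

Step 10
Reactants: 15 cis-fused 4,6-diaryl furofuranone (racemic)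
Product: 16 meso-2,5-bis(4-hydroxy-3,5-dimethoxyphenyl)oxolane-3,4-diyldimethanol (target)
Conditions: LiAlH4 (6 equiv), THF, 0 °C → rt; EtOAc quench, then aq. potassium sodium tartrate
Reagents that add atoms: none
Why: LiAlH4 reduces the lactone to the 1,4-diol and cleaves both aryl pivalates in the same operation without touching a stereocentre, so the cis lactone becomes the cis pair of CH2OH groups of the meso target.

Compound list
1 | 4-bromo-2,6-dimethoxyphenol | COc1cc(Br)cc(OC)c1O | starting material
2 | 4-bromo-2,6-dimethoxyphenyl pivalate | COc1cc(Br)cc(OC)c1OC(=O)C(C)(C)C | intermediate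
3 | propargyl alcohol (prop-2-yn-1-ol) | C#CCO | starting material
4 | 4-(3-hydroxyprop-1-yn-1-yl)-2,6-dimethoxyphenyl pivalate | COc1cc(C#CCO)cc(OC)c1OC(=O)C(C)(C)C | intermediate
5 | 4-[(Z)-3-hydroxyprop-1-en-1-yl]-2,6-dimethoxyphenyl pivalate | COc1cc(/C=C\CO)cc(OC)c1OC(=O)C(C)(C)C | intermediate
6 | methyl malonyl chloride (methyl 3-chloro-3-oxopropanoate) | COC(=O)CC(Cl)=O | starting material
7 | methyl (Z)-3-[3,5-dimethoxy-4-(pivaloyloxy)phenyl]prop-2-en-1-yl malonate | COc1cc(/C=C\COC(=O)CC(=O)OC)cc(OC)c1OC(=O)C(C)(C)C | intermediate
8 | methyl (Z)-3-[3,5-dimethoxy-4-(pivaloyloxy)phenyl]prop-2-en-1-yl 2-diazomalonate | COc1cc(/C=C\COC(=O)C(=[N+]=[N-])C(=O)OC)cc(OC)c1OC(=O)C(C)(C)C | intermediate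
9 | methyl 6-[3,5-dimethoxy-4-(pivaloyloxy)phenyl]-2-oxo-3-oxabicyclo[3.1.0]hexane-1-carboxylate, aryl endo (cis to the lactone CH2 and carbonyl), racemic | COC(=O)[C@@]12C(=O)OC[C@@H]1[C@@H]2c3cc(OC)c(OC(=O)C(C)(C)C)c(OC)c3 | intermediate
10 | syringaldehyde (4-hydroxy-3,5-dimethoxybenzaldehyde) | COc1cc(C=O)cc(OC)c1O | starting material
11 | 4-formyl-2,6-dimethoxyphenyl pivalate | COc1cc(C=O)cc(OC)c1OC(=O)C(C)(C)C | intermediate
12 | ring-opened oxocarbenium / lactone–ester enolate zwitterion (tin-bound in the flask), benzylic C–O formed with inversion | COc1cc([C@@H]([O+]=Cc3cc(OC)c(OC(=O)C(C)(C)C)c(OC)c3)[C@H]4COC(=O)C4=C([O-])OC)cc(OC)c1OC(=O)C(C)(C)C | intermediate (not isolated)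
13 | methyl 4,6-bis[3,5-dimethoxy-4-(pivaloyloxy)phenyl]-1-oxotetrahydro-1H,3H-furo[3,4-c]furan-6a-carboxylate; cis-fused, both aryls on the convex face (cis to each other, trans to the lactone ring), racemic | COc1cc([C@H]2O[C@@H](c3cc(OC)c(OC(=O)C(C)(C)C)c(OC)c3)[C@]4(C(=O)OC)C(=O)OC[C@H]24)cc(OC)c1OC(=O)C(C)(C)C | intermediate
14 | lithium carboxylate of 13 (angular CO2Li) | COc1cc([C@H]2O[C@@H](c3cc(OC)c(OC(=O)C(C)(C)C)c(OC)c3)[C@]4(C(=O)[O-])C(=O)OC[C@H]24)cc(OC)c1OC(=O)C(C)(C)C.[Li+] | intermediate (not isolated)
15 | 4,6-bis[3,5-dimethoxy-4-(pivaloyloxy)phenyl]tetrahydro-1H,3H-furo[3,4-c]furan-1-one; cis-fused, both aryls on the convex face, racemic | COc1cc([C@H]2O[C@@H](c3cc(OC)c(OC(=O)C(C)(C)C)c(OC)c3)[C@@H]4C(=O)OC[C@H]24)cc(OC)c1OC(=O)C(C)(C)C | intermediate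
16 | [(2R,3S,4R,5S)-2,5-bis(4-hydroxy-3,5-dimethoxyphenyl)oxolane-3,4-diyl]dimethanol (meso; aryls cis, CH2OH groups cis, aryl/CH2OH trans) | COc1cc([C@H]2O[C@@H](c3cc(OC)c(O)c(OC)c3)[C@H](CO)[C@@H]2CO)cc(OC)c1O | target

Total step count: 10. Longest linear sequence: 9 steps (steps 1–6, then 8–10); step 7 is a one-step side branch.

Steps most likely to fail

Step 8. The pivaloyloxy-substituted ring is only a moderate donor and 11 only a moderate nucleophile. Ring opening may therefore be slower than Lewis-acid-induced cis-to-trans isomerisation of the cyclopropane, which would erode the configuration at the first aryl-bearing carbon, or slower than aldehyde oligomerisation. Fallback: the two bond formations are separated, setting out from 9 and returning at 13. Ring opening of 9 with water (Yb(OTf)3 cat., aqueous dioxane, rt), a far better nucleophile used in large excess, should give by SN2 attack at the benzylic carbon the γ-hydroxy lactone ester F1. Crude F1 and 11 are then condensed with TMSOTf in CH2Cl2 at −78 → 0 °C; hemiacetal ionisation gives the same oxocarbenium ion, which the enol of the lactone–ester captures in a Prins/aldol-type closure to 13.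

Step 9. At 130 °C in wet DMSO the pivalates may be partly hydrolysed. The transient lactone enolate may also open the oxolane ring by E1cB loss of the β-oxygen (a retro-oxa-Michael process), with scrambling at the adjacent benzylic carbon. Fallback: hydrolysis and thermal decarboxylation replace the nucleophilic demethylation, setting out from 13 and returning at 16. LiOH (excess) in THF/H2O at rt to 50 °C cleaves the methyl ester, the lactone and both pivalates. Acidification to pH 2 relactonises the cis hydroxy acid to the malonic half-acid lactone bisphenol F2. Heating F2 in dioxane at 100 °C expels CO2 to give the cis-fused bisphenol lactone F3, and LiAlH4 in THF reduces F3 to 16.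

Step 6. The Z-aryl group must fold into the endo position during intramolecular carbene transfer. Carbene dimerisation, attack on the arene, or a stepwise addition with loss of alkene geometry could compete. Fallback: the cyclopropane is made intermolecularly and the lactone closed afterwards, setting out from 5 and returning at 9. Silylation of 5 (TBSCl, imidazole, DMF) gives the silyl ether F4. Cyclopropanation of F4 with dimethyl diazomalonate (Rh2(esp)2 cat., CH2Cl2, rt) should give by syn addition the cis-2-aryl-3-(silyloxymethyl)cyclopropane-1,1-diester F5. HF·pyridine in THF followed by catalytic p-TsOH removes the silyl group, and the freed CH2OH lactonises onto the cis ester to give 9.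

Further compounds
F1 | step 8 | methyl 4-{[3,5-dimethoxy-4-(pivaloyloxy)phenyl](hydroxy)methyl}-2-oxooxolane-3-carboxylate (water adduct of 9, benzylic OH installed with inversion; C3 epimerisable) | COc1cc([C@@H](O)[C@H]2COC(=O)C2C(=O)OC)cc(OC)c1OC(=O)C(C)(C)C
F2 | step 9 | 4,6-bis(4-hydroxy-3,5-dimethoxyphenyl)-1-oxotetrahydro-1H,3H-furo[3,4-c]furan-6a-carboxylic acid (cis-fused, aryls on the convex face, racemic) | COc1cc([C@H]2O[C@@H](c3cc(OC)c(O)c(OC)c3)[C@]4(C(O)=O)C(=O)OC[C@H]24)cc(OC)c1O
F3 | step 9 | 4,6-bis(4-hydroxy-3,5-dimethoxyphenyl)tetrahydro-1H,3H-furo[3,4-c]furan-1-one (cis-fused, aryls on the convex face, racemic) | COc1cc([C@H]2O[C@@H](c3cc(OC)c(O)c(OC)c3)[C@@H]4C(=O)OC[C@H]24)cc(OC)c1O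
F4 | step 6 | 4-[(Z)-3-(tert-butyldimethylsilyloxy)prop-1-en-1-yl]-2,6-dimethoxyphenyl pivalate | COc1cc(/C=C\CO[Si](C)(C)C(C)(C)C)cc(OC)c1OC(=O)C(C)(C)C
F5 | step 6 | dimethyl cis-2-[3,5-dimethoxy-4-(pivaloyloxy)phenyl]-3-[(tert-butyldimethylsilyloxy)methyl]cyclopropane-1,1-dicarboxylate (racemic) | COC(=O)C1(C(=O)OC)[C@H](CO[Si](C)(C)C(C)(C)C)[C@@H]1c2cc(OC)c(OC(=O)C(C)(C)C)c(OC)c2
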